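**Retrosynthetic overview**
1. Target ⇒ acyclic (E,E,E,E)-tetraenyl keto acid: the cyclopentanone ring A and the cyclohexene ring B close together in the last operation by an intramolecular Diels–Alder reaction (bonds C3a–C7a and C4–C5). It is run on the unprotected ketone and free acid, unveiled in the flask by oxidation of a carbinol.
2. Carbinol acid ⇒ trienal + chiral vinylketene silyl N,O-acetal (vinylogous Mukaiyama aldol, C2–C3 bond; sets C3, the carbinol centre is erased later).
3. Trienal ⇒ (R)-Roche ester (source of C1) by three E-selective olefinations; N,O-acetal ⇒ (E)-2-ethylhex-2-enoic acid + valine-derived oxazolidinone.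
4. Ring order: no ring is made before the last step; rings A and B then form at the same time.

Assumption: the target is taken exactly as the SMILES shows, i.e. the (1S,3S,3aR,4R,5S,7aR) acid with an E-styryl group; indene numbering is used for the bicycle (C1 Me, C2 C=O, C3 Et, C4 Et/CO2H, C5 Et/styryl, C7 Me).

**Step 1**
Reactants: 1 methyl (R)-3-hydroxy-2-methylpropanoate; 2 tert-butyldimethylsilyl chloride
Product: 3 methyl (R)-3-((tert-butyldimethylsilyl)oxy)-2-methylpropanoate
Conditions: imidazole, CH2Cl2, 0 °C to rt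
Reagents that add atoms: tert-butyldimethylsilyl chloride, CC(C)(C)[Si](C)(C)Cl
Why: Imidazole-promoted silyl ether formation masks the primary alcohol so that the ester can be reduced; the stereocentre is not touched.

**Step 2**
Reactants: 3 methyl (R)-3-((tert-butyldimethylsilyl)oxy)-2-methylpropanoate; 4 2-(triphenylphosphoranylidene)propanal
Product: 6 (S,E)-5-((tert-butyldimethylsilyl)oxy)-2,4-dimethylpent-2-enal, via silyloxy aldehyde 5 (not isolated)
Conditions: i-Bu2AlH, CH2Cl2, −78 °C; aq. KNaC4H4O6 (potassium sodium tartrate) work-up; crude aldehyde + 4, toluene, 90 °C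
Reagents that add atoms: 2-(triphenylphosphoranylidene)propanal, CC(C=O)=P(c1ccccc1)(c1ccccc1)c1ccccc1
Why: Partial ester reduction stops at the aldehyde (stable aluminate at −78 °C) and the crude α-chiral aldehyde is trapped at once by a base-free Wittig olefination with a stabilised ylide, giving the E-enal without epimerisation (R becomes S only through the change in CIP ranking).

**Step 3**
Reactants: 6 (S,E)-5-((tert-butyldimethylsilyl)oxy)-2,4-dimethylpent-2-enal; 7 2-(triphenylphosphoranylidene)butanal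
Product: 8 (2E,4E,6S)-7-((tert-butyldimethylsilyl)oxy)-2-ethyl-4,6-dimethylhepta-2,4-dienal
Conditions: toluene, 110 °C
Reagents that add atoms: 2-(triphenylphosphoranylidene)butanal, CCC(C=O)=P(c1ccccc1)(c1ccccc1)c1ccccc1
Why: A second Wittig olefination with a formyl-stabilised ylide places the chain trans to the formyl group (2E), which becomes the E geometry of the later diene terminus carrying the ethyl group.

**Step 4**
Reactants: 8 (2E,4E,6S)-7-((tert-butyldimethylsilyl)oxy)-2-ethyl-4,6-dimethylhepta-2,4-dienal; 9 diethyl benzylphosphonate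
Product: 10 tert-butyl(((2S,3E,5E,7E)-6-ethyl-2,4-dimethyl-8-phenylocta-3,5,7-trien-1-yl)oxy)dimethylsilane
Conditions: NaH, THF, 0 °C to rt
Reagents that add atoms: diethyl benzylphosphonate, CCOP(=O)(Cc1ccccc1)OCC
Why: Horner–Wadsworth–Emmons olefination with the benzylic phosphonate anion gives the E-styryl unit; the silyl ether and the remote stereocentre are inert to these conditions.

**Step 5**
Reactants: 10 tert-butyl(((2S,3E,5E,7E)-6-ethyl-2,4-dimethyl-8-phenylocta-3,5,7-trien-1-yl)oxy)dimethylsilane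
Product: 11 (2S,3E,5E,7E)-6-ethyl-2,4-dimethyl-8-phenylocta-3,5,7-trien-1-ol
Conditions: Bu4NF, THF, 0 °C
Reagents that add atoms: none
Why: Fluoride-driven silyl ether cleavage frees the primary alcohol without touching the triene or the stereocentre.

**Step 6**
Reactants: 11 (2S,3E,5E,7E)-6-ethyl-2,4-dimethyl-8-phenylocta-3,5,7-trien-1-ol
Product: 12 (2S,3E,5E,7E)-6-ethyl-2,4-dimethyl-8-phenylocta-3,5,7-trienal
Conditions: Dess–Martin periodinane, NaHCO3, CH2Cl2, 0 °C; crude product used at once
Reagents that add atoms: none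
Why: Buffered Dess–Martin oxidation is neutral enough to give the β,γ-unsaturated α-methyl aldehyde without epimerisation or migration of the double bond into conjugation.

**Step 7**
Reactants: 13 (E)-2-ethylhex-2-enoic acid; 14 (S)-4-isopropyloxazolidin-2-one
Product: 16 (S,E)-3-(2-ethylhex-2-enoyl)-4-isopropyloxazolidin-2-one, via mixed pivalic anhydride 15 (not isolated)
Conditions: t-BuCOCl, Et3N, THF, −20 °C; then 14, LiCl, rt
Reagents that add atoms: (S)-4-isopropyloxazolidin-2-one, CC(C)[C@H]1COC(=O)N1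
Why: N-acylation of the oxazolidinone through the mixed anhydride (LiCl/Et3N acylation) occurs at the less hindered enoyl carbonyl and leaves the E-alkene intact.

**Step 8**
Reactants: 16 (S,E)-3-(2-ethylhex-2-enoyl)-4-isopropyloxazolidin-2-one; 2 tert-butyldimethylsilyl chloride
Product: 17 (S)-3-((1E,3E)-1-((tert-butyldimethylsilyl)oxy)-2-ethylhexa-1,3-dien-1-yl)-4-isopropyloxazolidin-2-one
Conditions: NaN(SiMe3)2, THF, −78 °C; then 2
Reagents that add atoms: tert-butyldimethylsilyl chloride, CC(C)(C)[Si](C)(C)Cl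
Why: γ-Deprotonation of the enoyl imide gives the extended sodium dienolate, and O-silylation gives the E,E vinylketene silyl N,O-acetal (Kobayashi protocol).

**Step 9**
Reactants: 12 (2S,3E,5E,7E)-6-ethyl-2,4-dimethyl-8-phenylocta-3,5,7-trienal; 17 (S)-3-((1E,3E)-1-((tert-butyldimethylsilyl)oxy)-2-ethylhexa-1,3-dien-1-yl)-4-isopropyloxazolidin-2-one
Product: 18 (S)-3-((2E,4S,5R,6S,7E,9E,11E)-2,4,10-triethyl-5-hydroxy-6,8-dimethyl-12-phenyldodeca-2,7,9,11-tetraenoyl)-4-isopropyloxazolidin-2-one
Conditions: TiCl4, CH2Cl2, −78 °C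
Reagents that add atoms: N,O-acetal 17, CC/C=C/C(CC)=C(/O[Si](C)(C)C(C)(C)C)N1[C@@H](C(C)C)COC1=O
Why: Kobayashi vinylogous Mukaiyama aldol reaction: the TiCl4-bound aldehyde attacks the γ-carbon on the face away from the isopropyl group (sets 4S) through the anti open transition state (sets 5R), which is also the Felkin–Anh sense for the (2S)-aldehyde, so reagent and substrate control reinforce each other and the E-enoyl imide is restored.

**Step 10**
Reactants: 18 (S)-3-((2E,4S,5R,6S,7E,9E,11E)-2,4,10-triethyl-5-hydroxy-6,8-dimethyl-12-phenyldodeca-2,7,9,11-tetraenoyl)-4-isopropyloxazolidin-2-one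
Product: 19 (2E,4S,5R,6S,7E,9E,11E)-2,4,10-triethyl-5-hydroxy-6,8-dimethyl-12-phenyldodeca-2,7,9,11-tetraenoic acid
Conditions: LiOH, H2O2, THF/H2O, 0 °C; then Na2SO3; 1 M HCl to pH 3
Reagents that add atoms: hydrogen peroxide, OO
Why: Exocyclic imide cleavage by LiOOH (Evans hydrolysis) removes the auxiliary while the acyl carbon is still unhindered; hydroperoxide neither epimerises C4 nor epoxidises the electron-rich triene.

**Step 11**
Reactants: 19 (2E,4S,5R,6S,7E,9E,11E)-2,4,10-triethyl-5-hydroxy-6,8-dimethyl-12-phenyldodeca-2,7,9,11-tetraenoic acid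
Product: 21 (1S,3S,3aR,4R,5S,7aR)-3,4,5-triethyl-1,7-dimethyl-2-oxo-5-[(E)-2-phenylethenyl]-2,3,3a,4,5,7a-hexahydro-1H-indene-4-carboxylic acid, via keto acid 20 (not isolated)
Conditions: Dess–Martin periodinane, NaHCO3, CH2Cl2, 0 °C; aq. Na2S2O3 wash; then toluene, BHT, 60–80 °C
Reagents that add atoms: none
Why: Dess–Martin oxidation erases the carbinol centre and frees keto acid 20, which closes both rings at once by a thermal intramolecular Diels–Alder reaction (type 1, three-atom tether): A(1,3) strain makes C1–H eclipse the diene (against the C7 methyl) and C3–H eclipse the dienophile (against the C4 ethyl), so the tether can reach only one face of each π-system and these faces meet only in the trans-fused transition state with CO2H endo, which sets C3a, C4, C5 and C7a together, the E geometries fixing the cis relation of the two ethyl groups on C4 and C5.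

**Compound list**
1 | methyl (R)-3-hydroxy-2-methylpropanoate ((R)-Roche ester) | OC[C@@H](C)C(=O)OC | starting material
2 | tert-butyldimethylsilyl chloride | CC(C)(C)[Si](C)(C)Cl | starting material
3 | methyl (R)-3-((tert-butyldimethylsilyl)oxy)-2-methylpropanoate | CC(C)(C)[Si](C)(C)OC[C@@H](C)C(=O)OC | intermediate
4 | 2-(triphenylphosphoranylidene)propanal | CC(C=O)=P(c1ccccc1)(c1ccccc1)c1ccccc1 | starting material
5 | (R)-3-((tert-butyldimethylsilyl)oxy)-2-methylpropanal | CC(C)(C)[Si](C)(C)OC[C@@H](C)C=O | intermediate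
6 | (S,E)-5-((tert-butyldimethylsilyl)oxy)-2,4-dimethylpent-2-enal | CC(C)(C)[Si](C)(C)OC[C@@H](C)/C=C(\C)C=O | intermediate
7 | 2-(triphenylphosphoranylidene)butanal | CCC(C=O)=P(c1ccccc1)(c1ccccc1)c1ccccc1 | starting material
8 | (2E,4E,6S)-7-((tert-butyldimethylsilyl)oxy)-2-ethyl-4,6-dimethylhepta-2,4-dienal | CC(C)(C)[Si](C)(C)OC[C@@H](C)/C=C(C)/C=C(\CC)C=O | intermediate
9 | diethyl benzylphosphonate | CCOP(=O)(Cc1ccccc1)OCC | starting material
10 | tert-butyl(((2S,3E,5E,7E)-6-ethyl-2,4-dimethyl-8-phenylocta-3,5,7-trien-1-yl)oxy)dimethylsilane | CC(C)(C)[Si](C)(C)OC[C@@H](C)/C=C(C)/C=C(CC)/C=C/c1ccccc1 | intermediate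
11 | (2S,3E,5E,7E)-6-ethyl-2,4-dimethyl-8-phenylocta-3,5,7-trien-1-ol | OC[C@@H](C)/C=C(C)/C=C(CC)/C=C/c1ccccc1 | intermediate
12 | (2S,3E,5E,7E)-6-ethyl-2,4-dimethyl-8-phenylocta-3,5,7-trienal | O=C[C@@H](C)/C=C(C)/C=C(CC)/C=C/c1ccccc1 | intermediate
13 | (E)-2-ethylhex-2-enoic acid | CCC/C=C(\CC)C(=O)O | starting material
14 | (S)-4-isopropyloxazolidin-2-one | CC(C)[C@H]1COC(=O)N1 | starting material
15 | (E)-2-ethylhex-2-enoic pivalic anhydride | CCC/C=C(\CC)C(=O)OC(=O)C(C)(C)C | intermediate
16 | (S,E)-3-(2-ethylhex-2-enoyl)-4-isopropyloxazolidin-2-one | CCC/C=C(\CC)C(=O)N1[C@@H](C(C)C)COC1=O | intermediate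
17 | (S)-3-((1E,3E)-1-((tert-butyldimethylsilyl)oxy)-2-ethylhexa-1,3-dien-1-yl)-4-isopropyloxazolidin-2-one | CC/C=C/C(CC)=C(/O[Si](C)(C)C(C)(C)C)N1[C@@H](C(C)C)COC1=O | intermediate
18 | (S)-3-((2E,4S,5R,6S,7E,9E,11E)-2,4,10-triethyl-5-hydroxy-6,8-dimethyl-12-phenyldodeca-2,7,9,11-tetraenoyl)-4-isopropyloxazolidin-2-one | O=C(/C(CC)=C/[C@H](CC)[C@H](O)[C@@H](C)/C=C(C)/C=C(CC)/C=C/c1ccccc1)N1[C@@H](C(C)C)COC1=O | intermediate
19 | (2E,4S,5R,6S,7E,9E,11E)-2,4,10-triethyl-5-hydroxy-6,8-dimethyl-12-phenyldodeca-2,7,9,11-tetraenoic acid | O=C(O)/C(CC)=C/[C@H](CC)[C@H](O)[C@@H](C)/C=C(C)/C=C(CC)/C=C/c1ccccc1 | intermediate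
20 | (2E,4S,6S,7E,9E,11E)-2,4,10-triethyl-6,8-dimethyl-5-oxo-12-phenyldodeca-2,7,9,11-tetraenoic acid | O=C(O)/C(CC)=C/[C@H](CC)C(=O)[C@@H](C)/C=C(C)/C=C(CC)/C=C/c1ccccc1 | intermediate
21 | (1S,3S,3aR,4R,5S,7aR)-3,4,5-triethyl-1,7-dimethyl-2-oxo-5-[(E)-2-phenylethenyl]-2,3,3a,4,5,7a-hexahydro-1H-indene-4-carboxylic acid (CNP0178058.1) | CC[C@@H]1C(=O)[C@@H](C)[C@@H]2C(C)=C[C@@](/C=C/c3ccccc3)(CC)[C@](CC)(C(=O)O)[C@H]21 | target

**Step count and risks**
Total step count: 11. Longest linear sequence: 9 steps (steps 1–6, 9, 10, 11 from compound 1).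

The three steps most likely to fail:

- **Step 11.** Keto acid 20 is a vinylogous β-keto acid, so C3 may epimerise (or the C1–H/diene may drift into conjugation) before cycloaddition, and the C3 epimer would give the cis-fused adduct. The bond between two fully substituted carbons may also demand more heat than 20 tolerates. Fallback: set out from 19 and cyclise first at the carbinol stage, where C3 cannot epimerise (toluene, BHT, 80–110 °C). The same trans-fused, CO2H-endo Diels–Alder reaction gives (1S,2R,3S,3aR,4R,5S,7aR)-3,4,5-triethyl-2-hydroxy-1,7-dimethyl-5-[(E)-2-phenylethenyl]-2,3,3a,4,5,7a-hexahydro-1H-indene-4-carboxylic acid F1. Its oxidation with Dess–Martin periodinane (NaHCO3, CH2Cl2) comes back to the route at 21.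

- **Step 9.** Aldehyde 12 is a β,γ-unsaturated α-methyl aldehyde with an acid-sensitive aryl triene, and TiCl4 may decompose it, or the doubly ethyl-substituted N,O-acetal 17 may add sluggishly. The facial sense of 17 rests on the Kobayashi model and should be confirmed on the adduct. Fallback: set out from acid 13 and drop the auxiliary. Double deprotonation (LiN(i-Pr)2, 2.2 equiv, THF, −78 °C) and silylation with Me3SiCl give (((3E)-2-ethylhexa-1,3-diene-1,1-diyl)bis(oxy))bis(trimethylsilane) F2. F2 is added to 12 with BF3·OEt2 in CH2Cl2 at −78 °C under Felkin–Anh control from 12 alone. Aqueous work-up gives the free acid and comes back to the route at 19 (C4 epimers removed by chromatography), so steps 7, 8 and 10 fall away.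

- **Step 3.** The α-methyl enal 6 is hindered and the formyl ylide 7 is weakly nucleophilic, so the reaction may stall or homologate twice. Fallback: set out from 6 and use a Horner–Wadsworth–Emmons reaction with triethyl 2-phosphonobutanoate (NaH, THF, 0 °C), which gives ethyl (2E,4E,6S)-7-((tert-butyldimethylsilyl)oxy)-2-ethyl-4,6-dimethylhepta-2,4-dienoate F3. Reduction with i-Bu2AlH (CH2Cl2, −78 °C) gives (2E,4E,6S)-7-((tert-butyldimethylsilyl)oxy)-2-ethyl-4,6-dimethylhepta-2,4-dien-1-ol F4. Allylic oxidation with MnO2 (CH2Cl2, rt) comes back to the route at 8.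

**Further compounds**
F1 | step 11 | (1S,2R,3S,3aR,4R,5S,7aR)-3,4,5-triethyl-2-hydroxy-1,7-dimethyl-5-[(E)-2-phenylethenyl]-2,3,3a,4,5,7a-hexahydro-1H-indene-4-carboxylic acid | CC[C@@H]1[C@H](O)[C@@H](C)[C@@H]2C(C)=C[C@@](/C=C/c3ccccc3)(CC)[C@](CC)(C(=O)O)[C@H]21
F2 | step 9 | (((3E)-2-ethylhexa-1,3-diene-1,1-diyl)bis(oxy))bis(trimethylsilane) | CC/C=C/C(CC)=C(O[Si](C)(C)C)O[Si](C)(C)C
F3 | step 3 | ethyl (2E,4E,6S)-7-((tert-butyldimethylsilyl)oxy)-2-ethyl-4,6-dimethylhepta-2,4-dienoate | CC(C)(C)[Si](C)(C)OC[C@@H](C)/C=C(C)/C=C(\CC)C(=O)OCC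
F4 | step 3 | (2E,4E,6S)-7-((tert-butyldimethylsilyl)oxy)-2-ethyl-4,6-dimethylhepta-2,4-dien-1-ol | CC(C)(C)[Si](C)(C)OC[C@@H](C)/C=C(C)/C=C(\CC)CO
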